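**Plan**

1. Retrosynthesis: the hydroxyquinone is traced back, through a 4-ethoxy-1,2-benzoquinone, to a 2-allyl-4-chloro-3-ethoxy-5-methylphenol (ortho-oxygenation, then hydrolysis of the ethyl vinylogous ester). The side chain is cut at its trisubstituted C=C (cross-metathesis) and at the carbinol C–H (enone reduction). The benzene ring is cut between the C(OH) carbon and the carbon that carries the side chain, and between C(Cl) and C(OEt).
2. Enabling feature: in the six-membered ring, the run C(OH)–C(H, later O)–C(CH3)–C(Cl) is the O=C–CH=C(CH3)–CCl skeleton of a 4-chlorocyclobutenone. The other two ring atoms, C(OEt) and C(side chain), are an α-ethoxyalkenyl unit. Joined at the C(Cl) carbon they give a 4-alkenylcyclobutenone whose strain-driven 4π opening yields a dienylketene with the C(OH) carbon and the side-chain carbon at its two ends.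
3. Forward order: dichloroketene/propyne [2+2] gives the cyclobutenone; Stille coupling and in situ ring expansion build the arene with OH, allyl, OEt, Cl, CH3 and H in place. The cyclohexanone ring is made separately and joined through the allyl group by cross-metathesis. The quinone is unveiled last.
4. Stereochemistry: the secondary ring methyl next to the quaternary carbon is set by an organocatalytic Michael addition. The quaternary centre is relayed from it by anti cuprate addition, and the α-keto methyl by equilibration. The carbinol is set by CBS reduction (catalyst control), and the E alkene by thermodynamically controlled cross-metathesis.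

Key step: step 4

Remark: the 2-hydroxy-1,4-benzoquinone and its 4-hydroxy-1,2-benzoquinone form are tautomers of one compound, so hydrolysis of the 4-ethoxy-1,2-benzoquinone gives the target directly.

**Route**

Step 1
Reactants: 1 trichloroacetyl chloride; 2 propyne
Product: 4 4,4-dichloro-3-methylcyclobut-2-en-1-one, via dichloroketene 3 (not isolated)
Conditions: Zn(Cu) (zinc–copper couple), POCl3, Et2O, 2 (excess), 0 °C → rt
Reagents that add atoms: none
Why: Ketene–alkyne [2+2] cycloaddition: dichloroketene from zinc dechlorination of 1 bonds through its carbonyl carbon to the terminal alkyne carbon, so the methyl ends up on C3 next to the CCl2 carbon.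

Step 2
Reactants: 5 ethoxyethyne; 6 allyl bromide
Product: 8 5-ethoxypent-1-en-4-yne, via lithium ethoxyacetylide 7 (not isolated)
Conditions: n-BuLi, THF, −78 °C; then CuBr·SMe2 (10 mol %), 6, −78 °C → rt
Reagents that add atoms: none
Why: Copper-catalysed allylation of a metalated alkynyl ether is a standard entry to 1-alkoxy-1-alkynes, and SN2 and SN2' attack on allyl bromide give the same product.

Step 3
Reactants: 8 5-ethoxypent-1-en-4-yne
Product: 9 (E)-tributyl(1-ethoxypenta-1,4-dien-1-yl)stannane
Conditions: Bu3SnH, Pd(PPh3)4 (2 mol %), THF, 0 °C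
Reagents that add atoms: tributyltin hydride CCCC[SnH](CCCC)CCCC
Why: Palladium-catalysed hydrostannation of a 1-alkoxy-1-alkyne is a syn addition that should place tin on the oxygen-bearing carbon, and the ynol ether should react far faster than the isolated terminal alkene.

Step 4
Reactants: 4 4,4-dichloro-3-methylcyclobut-2-en-1-one; 9 (E)-tributyl(1-ethoxypenta-1,4-dien-1-yl)stannane
Product: 13 2-allyl-4-chloro-3-ethoxy-5-methylphenol, via 4-alkenyl-4-chlorocyclobutenone 10 (not isolated), via dienylketene 11 (not isolated), via cyclohexadienone 12 (not isolated)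
Conditions: PdCl2(PhCN)2 (5 mol %), tri(2-furyl)phosphine (10 mol %), dioxane, 50 °C → 100 °C
Reagents that add atoms: none
Why: Proposed new method: zerovalent palladium should insert into one of the two allylic, α-keto C–Cl bonds of 4, transmetalation with the electron-rich stannane 9 and reductive elimination should give 10, and the strained ring of 10 then opens in a conrotatory 4π process (chlorine rotating outward, the alkenyl group inward) to the dienylketene 11, whose ketene carbon and enol-ether CH terminus close in a thermal disrotatory 6π electrocyclization to 12, which tautomerizes to the phenol. The closest known reaction type is the Stille coupling of 4-chlorocyclobut-2-enones with alkenylstannanes that is followed in situ by the same ring expansion to phenols; new is the geminal dichloride, one chlorine of which is kept and becomes the aryl chloride. The six-membered ring closes in the 6π electrocyclization (bond between the future C–OH carbon and the allyl-bearing carbon), driven by release of cyclobutenone strain and by aromatization, and no stereocenter is formed. The step needs mono-coupling at the CCl2 carbon: the remaining C–Cl of 10 is tertiary and hindered, and 10 is drained by ring opening at the reaction temperature. The positions of OH, H, CH3, Cl, OEt and allyl follow from the connectivity of 4 and 9 alone, and the E geometry of 9 turns the allyl-bearing CH outward so that its carbon is free to bond.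

Step 5
Reactants: 14 propanal; 15 pent-1-en-3-one
Product: 17 (S)-2,4-dimethylcyclohex-2-en-1-one, via (S)-2-methyl-5-oxoheptanal 16 (not isolated)
Conditions: (R)-2-[methoxy(diphenyl)methyl]pyrrolidine (5 mol %), ethyl 3,4-dihydroxybenzoate (20 mol %), neat, 4 °C; then aq. KOH (0.1 M), n-Bu4NOH (cat.), Et2O/THF, 40 °C
Reagents that add atoms: none
Why: Enamine-catalysed Michael addition in which the diphenyl(methoxy)methyl group shields one face of the (E)-enamine of propanal, so the (R)-catalyst should give the (S)-aldehyde 16, and the base then closes the ring by intramolecular aldol condensation of the ethyl ketone onto the aldehyde without touching a bond of the new stereocenter.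

Step 6
Reactants: 17 (S)-2,4-dimethylcyclohex-2-en-1-one
Product: 18 trimethyl{[(3R,4S)-2,4-dimethyl-3-(prop-2-en-1-yl)cyclohex-1-en-1-yl]oxy}silane
Conditions: allylMgBr, CuBr·SMe2 (1.5 equiv), TMSCl, THF, −78 °C; Et3N work-up
Reagents that add atoms: allylmagnesium bromide C=CC[Mg]Br; chlorotrimethylsilane C[Si](C)(C)Cl
Why: TMSCl-accelerated conjugate addition of an allylcopper reagent traps the regiodefined enolate as its silyl enol ether; the allyl group should enter anti to the C4 methyl, but this C3 configuration is erased in the next step.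

Step 7
Reactants: 18 silyl enol ether
Product: 19 (S)-2,4-dimethyl-3-(prop-2-en-1-yl)cyclohex-2-en-1-one
Conditions: Pd(OAc)2 (10 mol %), O2 (1 atm), DMSO, rt
Reagents that add atoms: none
Why: Saegusa–Ito oxidation, in which the palladium enolate at C2 undergoes β-hydride elimination of the ring C3–H (syn to palladium, which sits trans to the allyl group) to give the conjugated tetrasubstituted enone with the C4 stereocenter untouched.

Step 8
Reactants: 19 (S)-2,4-dimethyl-3-(prop-2-en-1-yl)cyclohex-2-en-1-one
Product: 21 (2S,3S,4S)-2,3,4-trimethyl-3-(prop-2-en-1-yl)cyclohexan-1-one, via lithium enolate 20 (not isolated)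
Conditions: Me2CuLi (from MeLi and CuI), BF3·OEt2, Et2O, −78 → −20 °C; then H2O; then NaOMe (cat.), MeOH, rt
Reagents that add atoms: lithium dimethylcuprate [Li+].C[Cu-]C
Why: Lewis-acid-assisted cuprate conjugate addition to a 4-substituted cyclohexenone occurs by axial attack anti to the C4 methyl, which sets the quaternary C3 (new methyl trans to the C4 methyl, allyl cis), and base equilibration should place the epimerizable C2 methyl equatorial (all three methyls equatorial, allyl axial).

Step 9
Reactants: 21 (2S,3S,4S)-2,3,4-trimethyl-3-(prop-2-en-1-yl)cyclohexan-1-one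
Product: 22 (6S,7S,8S)-6,7,8-trimethyl-7-(prop-2-en-1-yl)-1,4-dioxaspiro[4.5]decane
Conditions: TMSOCH2CH2OTMS, TMSOTf (5 mol %), CH2Cl2, −78 → −20 °C
Reagents that add atoms: 1,2-bis(trimethylsilyloxy)ethane C[Si](C)(C)OCCO[Si](C)(C)C
Why: Noyori ketalization at low temperature masks the ketone for the later borane reduction without acid-mediated epimerization of the α-stereocenter.

Step 10
Reactants: 22 dioxolane
Product: 23 2-[(6S,7S,8S)-6,7,8-trimethyl-1,4-dioxaspiro[4.5]decan-7-yl]acetaldehyde
Conditions: O3, CH2Cl2, −78 °C; then Me2S, −78 °C → rt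
Reagents that add atoms: ozone [O-][O+]=O
Why: Ozonolysis with reductive work-up cleaves the only alkene to the aldehyde, and the dioxolane is stable under these conditions.

Step 11
Reactants: 23 aldehyde
Product: 24 3-methyl-1-[(6S,7S,8S)-6,7,8-trimethyl-1,4-dioxaspiro[4.5]decan-7-yl]but-3-en-2-ol (both carbinol epimers)
Conditions: isopropenylMgBr, THF, −78 → 0 °C; then H2O
Reagents that add atoms: isopropenylmagnesium bromide CC(=C)[Mg]Br
Why: Grignard 1,2-addition to the aldehyde; the carbinol configuration is irrelevant because it is oxidized in the next step.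

Step 12
Reactants: 24 allylic alcohol
Product: 25 3-methyl-1-[(6S,7S,8S)-6,7,8-trimethyl-1,4-dioxaspiro[4.5]decan-7-yl]but-3-en-2-one
Conditions: Dess–Martin periodinane, pyridine, CH2Cl2, 0 °C → rt
Reagents that add atoms: none
Why: Buffered Dess–Martin oxidation of the secondary allylic alcohol gives the isopropenyl ketone without alkene migration or loss of the ketal.

Step 13
Reactants: 25 isopropenyl ketone; 13 2-allyl-4-chloro-3-ethoxy-5-methylphenol (excess)
Product: 26 (3E)-5-(3-chloro-2-ethoxy-6-hydroxy-4-methylphenyl)-3-methyl-1-[(6S,7S,8S)-6,7,8-trimethyl-1,4-dioxaspiro[4.5]decan-7-yl]pent-3-en-2-one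
Conditions: second-generation Hoveyda–Grubbs catalyst RuCl2(H2IMes)(=CH-C6H4-2-OiPr) (10 mol %), 1,4-benzoquinone (10 mol %), toluene, 60 °C
Reagents that add atoms: none
Why: Olefin cross-metathesis between a terminal allylarene and a 1,1-disubstituted enone should give the conjugated trisubstituted enone with thermodynamic E selectivity, with benzoquinone suppressing isomerization of the allylphenol.

Step 14
Reactants: 26 enone
Product: 27 (2S,3E)-5-(3-chloro-2-ethoxy-6-hydroxy-4-methylphenyl)-3-methyl-1-[(6S,7S,8S)-6,7,8-trimethyl-1,4-dioxaspiro[4.5]decan-7-yl]pent-3-en-2-ol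
Conditions: (R)-2-methyl-CBS-oxazaborolidine (20 mol %), BH3·SMe2, THF, −30 °C; then MeOH
Reagents that add atoms: none
Why: Corey–Bakshi–Shibata reduction in which the α-methylalkenyl group acts as the large and the CH2 group as the small substituent, so the (R)-oxazaborolidine should give the (S)-allylic alcohol under catalyst control while the ketal shields the ring ketone.

Step 15
Reactants: 27 allylic alcohol
Product: 29 4-chloro-3-ethoxy-5-methyl-2-{(2E,4S)-3-methyl-4-(triethylsilyloxy)-5-[(6S,7S,8S)-6,7,8-trimethyl-1,4-dioxaspiro[4.5]decan-7-yl]pent-2-en-1-yl}phenol, via bis(triethylsilyl) ether 28 (not isolated)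
Conditions: TESCl (2.5 equiv), imidazole, DMF, 0 °C → rt; then K2CO3 (cat.), MeOH, 0 °C
Reagents that add atoms: chlorotriethylsilane CC[Si](Cl)(CC)CC
Why: Both hydroxyls are silylated and the far more labile aryl silyl ether is then removed by mild base-catalysed methanolysis, which leaves the allylic alcohol protected against the oxidant of the last step.

Step 16
Reactants: 29 phenol
Product: 31 2-chloro-5-hydroxy-3-methyl-6-{(2E,4S)-4-hydroxy-3-methyl-5-[(1S,2S,6S)-1,2,6-trimethyl-3-oxocyclohexyl]pent-2-en-1-yl}cyclohexa-2,5-diene-1,4-dione, via ortho-quinone 30 (not isolated)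
Conditions: IBX (1.2 equiv), DMF, rt; then aq. HCl (1 M), THF, 0 °C → rt
Reagents that add atoms: IBX (2-iodoxybenzoic acid) O=C1OI(=O)(O)c2ccccc12; water O
Why: IBX-mediated ortho-oxygenation of a phenol should occur at the only free ortho position to give the ortho-quinone, and aqueous acid then hydrolyses the 4-ethoxy-1,2-benzoquinone (a vinylogous ester) to the tautomeric 2-hydroxy-1,4-benzoquinone while removing the silyl ether and the dioxolane.

**Compound list**

1 | trichloroacetyl chloride | ClC(=O)C(Cl)(Cl)Cl | starting material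
2 | propyne | CC#C | starting material
3 | dichloroketene (formed in situ) | ClC(Cl)=C=O | intermediate
4 | 4,4-dichloro-3-methylcyclobut-2-en-1-one | CC1=CC(=O)C1(Cl)Cl | intermediate
5 | ethoxyethyne | CCOC#C | starting material
6 | allyl bromide | C=CCBr | starting material
7 | lithium ethoxyacetylide (formed in situ) | [Li]C#COCC | intermediate
8 | 5-ethoxypent-1-en-4-yne | C=CCC#COCC | intermediate
9 | (E)-tributyl(1-ethoxypenta-1,4-dien-1-yl)stannane | CCCC[Sn](CCCC)(CCCC)/C(OCC)=C/CC=C | intermediate
10 | 4-chloro-4-[(1Z)-1-ethoxypenta-1,4-dien-1-yl]-3-methylcyclobut-2-en-1-one (racemic, formed in situ) | CC1=CC(=O)C1(Cl)/C(OCC)=C/CC=C | intermediate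
11 | (3E,5Z)-4-chloro-5-ethoxy-3-methylnona-1,3,5,8-tetraen-1-one (dienylketene, formed in situ) | O=C=C/C(C)=C(Cl)\C(OCC)=C\CC=C | intermediate
12 | 4-chloro-5-ethoxy-3-methyl-6-(prop-2-en-1-yl)cyclohexa-2,4-dien-1-one (formed in situ) | CCOC1=C(Cl)C(C)=CC(=O)C1CC=C | intermediate
13 | 2-allyl-4-chloro-3-ethoxy-5-methylphenol | CCOc1c(Cl)c(C)cc(O)c1CC=C | intermediate
14 | propanal | CCC=O | starting material
15 | pent-1-en-3-one | CCC(=O)C=C | starting material
16 | (S)-2-methyl-5-oxoheptanal (formed in situ) | O=C[C@@H](C)CCC(=O)CC | intermediate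
17 | (S)-2,4-dimethylcyclohex-2-en-1-one | O=C1CC[C@H](C)C=C1C | intermediate
18 | trimethyl{[(3R,4S)-2,4-dimethyl-3-(prop-2-en-1-yl)cyclohex-1-en-1-yl]oxy}silane | C[Si](C)(C)OC1=C(C)[C@H](CC=C)[C@@H](C)CC1 | intermediate
19 | (S)-2,4-dimethyl-3-(prop-2-en-1-yl)cyclohex-2-en-1-one | C=CCC1=C(C)C(=O)CC[C@@H]1C | intermediate
20 | lithium enolate of 21 (formed in situ) | C=CC[C@]1(C)C(C)=C([O-])CC[C@@H]1C.[Li+] | intermediate
21 | (2S,3S,4S)-2,3,4-trimethyl-3-(prop-2-en-1-yl)cyclohexan-1-one | C=CC[C@]1(C)[C@H](C)C(=O)CC[C@@H]1C | intermediate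
22 | (6S,7S,8S)-6,7,8-trimethyl-7-(prop-2-en-1-yl)-1,4-dioxaspiro[4.5]decane | C=CC[C@]1(C)[C@H](C)C2(OCCO2)CC[C@@H]1C | intermediate
23 | 2-[(6S,7S,8S)-6,7,8-trimethyl-1,4-dioxaspiro[4.5]decan-7-yl]acetaldehyde | O=CC[C@]1(C)[C@H](C)C2(OCCO2)CC[C@@H]1C | intermediate
24 | 3-methyl-1-[(6S,7S,8S)-6,7,8-trimethyl-1,4-dioxaspiro[4.5]decan-7-yl]but-3-en-2-ol (carbinol epimers) | C=C(C)C(O)C[C@]1(C)[C@H](C)C2(OCCO2)CC[C@@H]1C | intermediate
25 | 3-methyl-1-[(6S,7S,8S)-6,7,8-trimethyl-1,4-dioxaspiro[4.5]decan-7-yl]but-3-en-2-one | C=C(C)C(=O)C[C@]1(C)[C@H](C)C2(OCCO2)CC[C@@H]1C | intermediate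
26 | (3E)-5-(3-chloro-2-ethoxy-6-hydroxy-4-methylphenyl)-3-methyl-1-[(6S,7S,8S)-6,7,8-trimethyl-1,4-dioxaspiro[4.5]decan-7-yl]pent-3-en-2-one | CCOc1c(Cl)c(C)cc(O)c1C/C=C(\C)C(=O)C[C@]1(C)[C@H](C)C2(OCCO2)CC[C@@H]1C | intermediate
27 | (2S,3E)-5-(3-chloro-2-ethoxy-6-hydroxy-4-methylphenyl)-3-methyl-1-[(6S,7S,8S)-6,7,8-trimethyl-1,4-dioxaspiro[4.5]decan-7-yl]pent-3-en-2-ol | CCOc1c(Cl)c(C)cc(O)c1C/C=C(\C)[C@@H](O)C[C@]1(C)[C@H](C)C2(OCCO2)CC[C@@H]1C | intermediate
28 | bis(triethylsilyl) ether of 27 (aryl and carbinol oxygens silylated, formed in situ) | CCOc1c(Cl)c(C)cc(O[Si](CC)(CC)CC)c1C/C=C(\C)[C@@H](O[Si](CC)(CC)CC)C[C@]1(C)[C@H](C)C2(OCCO2)CC[C@@H]1C | intermediate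
29 | 4-chloro-3-ethoxy-5-methyl-2-{(2E,4S)-3-methyl-4-(triethylsilyloxy)-5-[(6S,7S,8S)-6,7,8-trimethyl-1,4-dioxaspiro[4.5]decan-7-yl]pent-2-en-1-yl}phenol | CCOc1c(Cl)c(C)cc(O)c1C/C=C(\C)[C@@H](O[Si](CC)(CC)CC)C[C@]1(C)[C@H](C)C2(OCCO2)CC[C@@H]1C | intermediate
30 | 5-chloro-4-ethoxy-6-methyl-3-{(2E,4S)-3-methyl-4-(triethylsilyloxy)-5-[(6S,7S,8S)-6,7,8-trimethyl-1,4-dioxaspiro[4.5]decan-7-yl]pent-2-en-1-yl}cyclohexa-3,5-diene-1,2-dione (formed in situ) | CCOC1=C(C/C=C(\C)[C@@H](O[Si](CC)(CC)CC)C[C@]2(C)[C@H](C)C3(OCCO3)CC[C@@H]2C)C(=O)C(=O)C(C)=C1Cl | intermediate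
31 | 2-chloro-5-hydroxy-3-methyl-6-{(2E,4S)-4-hydroxy-3-methyl-5-[(1S,2S,6S)-1,2,6-trimethyl-3-oxocyclohexyl]pent-2-en-1-yl}cyclohexa-2,5-diene-1,4-dione | CC1=C(Cl)C(=O)C(C/C=C(\C)[C@@H](O)C[C@]2(C)[C@H](C)C(=O)CC[C@@H]2C)=C(O)C1=O | target

**Count and risks**

Total steps: 16. Longest linear sequence: 12 steps (steps 5 to 16); steps 1 to 4 form the convergent branch.

Step 4 (Proposed new method). The gem-dichloride may couple twice, couple at C2 of the oxocyclobutenyl palladium intermediate, or decompose before transmetalation. The fallback introduces chlorine after the ring is made and uses only the established coupling. Compound 4 is monodechlorinated with zinc dust in acetic acid/TMEDA to 4-chloro-3-methylcyclobut-2-en-1-one F1. F1 undergoes the known palladium-catalysed coupling with 9 and in situ ring expansion to 2-allyl-3-ethoxy-5-methylphenol F2. Chlorination of F2 para to the hydroxyl (NCS in MeCN, or SO2Cl2 with a sulfide catalyst) then gives 13, where the route is rejoined. The price is a para-versus-ortho selectivity question that the main route avoids.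

Step 8. The cuprate may fail to add to the tetrasubstituted, γ-branched enone (no conversion, 1,2-addition or poor facial selectivity). The fallback delivers the methyl group as a cyclopropane methylene. Compound 19 is reduced under Luche conditions (NaBH4, CeCl3·7H2O) to (1S,4S)-2,4-dimethyl-3-(prop-2-en-1-yl)cyclohex-2-en-1-ol F3, with the hydroxyl trans to the C4 methyl (Mitsunobu inversion if the cis epimer prevails). Hydroxyl-directed Simmons–Smith cyclopropanation (Et2Zn, CH2I2) of the ring alkene gives 1,5-dimethyl-6-(prop-2-en-1-yl)bicyclo[4.1.0]heptan-2-ol F4, with the methylene on the hydroxyl face. Dess–Martin oxidation gives the cyclopropyl ketone 1,5-dimethyl-6-(prop-2-en-1-yl)bicyclo[4.1.0]heptan-2-one F5. Dissolving-metal reduction (Li, NH3, t-BuOH) cleaves the exocyclic cyclopropane bond that overlaps with the carbonyl, which leaves the methylene as the quaternary methyl trans to the C4 methyl. Protonation and base equilibration give 21.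

Step 16. The IBX oxidation may be unselective (attack at the doubly activated benzylic/allylic CH2, tautomerization or decomposition of the ortho-quinone, or displacement of the ring chloride during hydrolysis). The fallback brings in the ortho oxygen through carbon. Compound 29 is formylated at its only free ortho position (MgCl2, Et3N, paraformaldehyde, MeCN, reflux; Casnati–Skattebøl conditions) to 3-chloro-4-ethoxy-6-hydroxy-2-methyl-5-(side chain)benzaldehyde F6. Dakin oxidation (H2O2, aq. NaOH) and hydrolysis of the aryl formate give 4-chloro-5-ethoxy-3-methyl-6-(side chain)benzene-1,2-diol F7. Mild oxidation (Ag2O, Et2O) gives the ortho-quinone 30, which is hydrolysed with aqueous acid as in step 16.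

**Further compounds**

F1 | step 4 | 4-chloro-3-methylcyclobut-2-en-1-one (racemic) | CC1=CC(=O)C1Cl
F2 | step 4 | 2-allyl-3-ethoxy-5-methylphenol | CCOc1cc(C)cc(O)c1CC=C
F3 | step 8 | (1S,4S)-2,4-dimethyl-3-(prop-2-en-1-yl)cyclohex-2-en-1-ol | C=CCC1=C(C)[C@@H](O)CC[C@@H]1C
F4 | step 8 | 1,5-dimethyl-6-(prop-2-en-1-yl)bicyclo[4.1.0]heptan-2-ol (cyclopropane CH2 and OH on one face, anti to the C5 methyl) | C=CC[C@]12C[C@@]1(C)[C@@H](O)CC[C@@H]2C
F5 | step 8 | 1,5-dimethyl-6-(prop-2-en-1-yl)bicyclo[4.1.0]heptan-2-one (cyclopropane CH2 anti to the C5 methyl) | C=CC[C@]12C[C@@]1(C)C(=O)CC[C@@H]2C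
F6 | step 16 | 3-chloro-4-ethoxy-6-hydroxy-2-methyl-5-{(2E,4S)-3-methyl-4-(triethylsilyloxy)-5-[(6S,7S,8S)-6,7,8-trimethyl-1,4-dioxaspiro[4.5]decan-7-yl]pent-2-en-1-yl}benzaldehyde | CCOc1c(Cl)c(C)c(C=O)c(O)c1C/C=C(\C)[C@@H](O[Si](CC)(CC)CC)C[C@]1(C)[C@H](C)C2(OCCO2)CC[C@@H]1C
F7 | step 16 | 4-chloro-5-ethoxy-3-methyl-6-{(2E,4S)-3-methyl-4-(triethylsilyloxy)-5-[(6S,7S,8S)-6,7,8-trimethyl-1,4-dioxaspiro[4.5]decan-7-yl]pent-2-en-1-yl}benzene-1,2-diol | CCOc1c(Cl)c(C)c(O)c(O)c1C/C=C(\C)[C@@H](O[Si](CC)(CC)CC)C[C@]1(C)[C@H](C)C2(OCCO2)CC[C@@H]1C
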